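**Strategy.** Everything rests on making the C5–C5a bond (1-benzoxepine numbering of the target) as a C=C bond by an intramolecular Wittig olefination that closes a temporary butenolide. The step exploits the 1,4-relationship of the ether oxygen on C9a and the carbinol carbon C4 across C5a–C5: O1–C9a–C5a–C5–C4 is a latent γ-lactone, and C5a, flanked by the quaternary C6 and C9a of the cyclohexane, can serve as a non-enolisable ketone. The precursor is a brominated α-ketol that a ketene ylide acylates in the flask. Hydroxyl-directed hydrogenation then fixes C5a, and acetylide addition plus 7-endo oxa-Michael closure expands the lactone to the oxepane.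

Key step: step 6

Remark: target locants are those of (2R,4R,5aS,7S,9aS)-7-bromo-2-(bromomethyl)-6,6,9a-trimethyl-3-methylidenedecahydro-1-benzoxepin-4-ol; each intermediate is named with its own locants, and vinylsilanes 3–6 are carried as E/Z mixtures.

Step 1
Reactants: 1 6-methylhept-5-en-2-one
Product: 2 4-[(2R)-3,3-dimethyloxiran-2-yl]butan-2-one
Conditions: D-fructose-derived Shi ketone (30 mol%), Oxone, K2CO3, Bu4NHSO4 (cat.), MeCN/CH2(OMe)2/aq. Na2B4O7–EDTA buffer, 0 °C
Reagents that add atoms: Oxone (potassium peroxymonosulfate), [K+].[O-]S(=O)(=O)OO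
Why: Shi asymmetric epoxidation: the chiral dioxirane formed in the flask epoxidises the only alkene through the spiro transition state, which is expected to set the 2R oxirane centre (the later C7 of the target after one inversion), and the antipodal ketone catalyst would be used if the facial sense proved opposite.

Step 2
Reactants: 2 4-[(2R)-3,3-dimethyloxiran-2-yl]butan-2-one
Product: 3 {4-[(2R)-3,3-dimethyloxiran-2-yl]-2-methylbut-1-en-1-yl}trimethylsilane (E/Z mixture)
Conditions: LiCH(SiMe3)2 [from (Me3Si)2CH2, t-BuLi, THF/HMPA, −78 °C], CeCl3, THF, −78 °C → rt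
Reagents that add atoms: bis(trimethylsilyl)methyllithium, [Li]C([Si](C)(C)C)[Si](C)(C)C
Why: Peterson olefination: the cerium-modified bis-silyl carbanion should add to the methyl ketone without enolisation or epoxide opening and the β-silyl alkoxide eliminates silanolate to give the vinylsilane, whose E/Z ratio does not matter because the silicon-bearing carbon becomes sp2 again in step 4.

Step 3
Reactants: 3 {4-[(2R)-3,3-dimethyloxiran-2-yl]-2-methylbut-1-en-1-yl}trimethylsilane
Product: 5 (3R)-2-bromo-2,6-dimethyl-7-(trimethylsilyl)hept-6-en-3-ol, via silyl ether 4 (not isolated)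
Conditions: Me3SiBr, CH2Cl2, −78 °C; then citric acid, MeOH, 0 °C
Reagents that add atoms: bromotrimethylsilane, C[Si](C)(C)Br
Why: Silyl halide opening of an epoxide: O-silylation and SN1-like attack of bromide at the tertiary oxirane carbon give the tertiary bromide while the C–O bond at the stereocentre stays intact (3R retained), and mild acidic methanolysis frees the secondary alcohol without closing the epoxide again.

Step 4
Reactants: 5 (3R)-2-bromo-2,6-dimethyl-7-(trimethylsilyl)hept-6-en-3-ol
Product: 7 (4S)-4-bromo-1,3,3-trimethylcyclohex-1-ene, via triflate 6 (not isolated)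
Conditions: Tf2O, 2,6-di-tert-butyl-4-methylpyridine, CH2Cl2 (0.005 M), −78 → −20 °C
Reagents that add atoms: none
Why: Cation–olefin cyclisation started by an enantiopure bromonium ion and ended by a vinylsilane: the neighbouring bromine displaces the triflate from the back (inversion, giving 4S), the vinylsilane attacks the tertiary bromonium carbon through a chair (6-endo) and loss of silicon, directly or by protodesilylation of silicon-retaining alkenes in the acidic medium, leaves the double bond only between C1 and C2, while high dilution should let ring closure outrun racemising bromonium transfer between alkenes.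

Step 5
Reactants: 7 (4S)-4-bromo-1,3,3-trimethylcyclohex-1-ene
Product: 8 (2S,5S)-5-bromo-2-hydroxy-2,6,6-trimethylcyclohexan-1-one
Conditions: RuCl3 (1 mol%), Oxone, NaHCO3, EtOAc/MeCN/H2O, 0 °C → rt
Reagents that add atoms: Oxone (potassium peroxymonosulfate), [K+].[O-]S(=O)(=O)OO
Why: RuO4-catalysed ketohydroxylation: the [3+2] addition of RuO4 should take the alkene face opposite the pseudo-axial C3 methyl group of the half-chair with equatorial bromine, which places the new tertiary hydroxyl trans to bromine (2S), and the secondary ruthenate carbon is oxidised on to the ketone.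

Step 6
Reactants: 8 (2S,5S)-5-bromo-2-hydroxy-2,6,6-trimethylcyclohexan-1-one; 9 (triphenylphosphoranylidene)ketene
Product: 11 (5S,7aS)-5-bromo-4,4,7a-trimethyl-5,6,7,7a-tetrahydro-1-benzofuran-2(4H)-one, via ester ylide 10 (not isolated)
Conditions: toluene, reflux (110 °C)
Reagents that add atoms: none
Why: The tertiary hydroxyl adds across the C=C bond of the ketene ylide to give the ester-stabilised ylide 10, whose carbanion attacks the neighbouring ketone in a 5-exo-trig closure, and the oxaphosphetane collapses with loss of Ph3PO so that the C3=C3a bond of 11 (C5–C5a of the target) closes the butenolide ring. The closest known reaction type is the addition–intramolecular Wittig olefination of α-hydroxy ketones with this ylide to give butenolides. No stereocentre is formed: C3a becomes trigonal and is set in step 8, and the existing centres cannot epimerise because the ketone has no α-hydrogen and the β-bromide has no acidic hydrogen for elimination. The step needs intramolecular olefination of a ketone flanked by two quaternary carbons to beat intermolecular reaction; the short cis-constrained tether holds the ylide carbon against the carbonyl carbon, and the stabilised ylide tolerates the heating that this hindered carbonyl requires.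

Step 7
Reactants: 11 (5S,7aS)-5-bromo-4,4,7a-trimethyl-5,6,7,7a-tetrahydro-1-benzofuran-2(4H)-one
Product: 12 (1S,4S)-4-bromo-2-[(2Z)-2-hydroxyethylidene]-1,3,3-trimethylcyclohexan-1-ol
Conditions: DIBAL-H (3.5 equiv), CH2Cl2, −78 → 0 °C; aq. Rochelle salt
Reagents that add atoms: none
Why: Hydride reduction of a lactone: 1,2-reduction through the lactol aluminate opens the butenolide to the Z-allylic 1,4-diol, the alkene geometry being inherited from the ring, and the alkyl bromide is inert to DIBAL-H.

Step 8
Reactants: 12 (1S,4S)-4-bromo-2-[(2Z)-2-hydroxyethylidene]-1,3,3-trimethylcyclohexan-1-ol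
Product: 13 (1S,2S,4S)-4-bromo-2-(2-hydroxyethyl)-1,3,3-trimethylcyclohexan-1-ol
Conditions: [Ir(cod)(PCy3)(py)]PF6 (5 mol%), H2 (1 atm), CH2Cl2, 0 °C → rt
Reagents that add atoms: none
Why: Hydroxyl-directed homogeneous hydrogenation: the tertiary allylic hydroxyl binds iridium so that hydrogen is delivered to the exocyclic alkene from the face that carries this oxygen, which is also the face free of the two flanking axial methyl groups, so the new ring hydrogen at C2 should end cis to the hydroxyl (2S, the trans ring fusion of the target).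

Step 9
Reactants: 13 (1S,2S,4S)-4-bromo-2-(2-hydroxyethyl)-1,3,3-trimethylcyclohexan-1-ol
Product: 15 (3aS,5S,7aS)-5-bromo-4,4,7a-trimethylhexahydro-1-benzofuran-2(3H)-one, via lactol 14 (not isolated)
Conditions: TEMPO (10 mol%), PhI(OAc)2 (2.5 equiv), CH2Cl2, rt
Reagents that add atoms: none
Why: TEMPO/PhI(OAc)2 oxidation: only the primary alcohol is oxidised, the hydroxy aldehyde closes onto the tertiary hydroxyl and the lactol is oxidised on to the trans-fused γ-lactone without touching a stereocentre.

Step 10
Reactants: 15 (3aS,5S,7aS)-5-bromo-4,4,7a-trimethylhexahydro-1-benzofuran-2(3H)-one; 16 tert-butyldimethyl(prop-2-yn-1-yloxy)silane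
Product: 18 1-[(1S,3S,6S)-3-bromo-6-hydroxy-2,2,6-trimethylcyclohexyl]-5-[(tert-butyldimethylsilyl)oxy]pent-3-yn-2-one, via lithium acetylide 17 (not isolated)
Conditions: 16, n-BuLi, THF, −78 °C; then 15, −78 °C; AcOH quench
Reagents that add atoms: none
Why: Acetylide addition to a lactone: the lithium acetylide adds once to the lactone carbonyl and the lithium hemiketal alkoxide survives at low temperature, so quenching should give the ynone (in equilibrium with its five-membered alkynyl hemiketal) without over-addition.

Step 11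
Reactants: 18 1-[(1S,3S,6S)-3-bromo-6-hydroxy-2,2,6-trimethylcyclohexyl]-5-[(tert-butyldimethylsilyl)oxy]pent-3-yn-2-one
Product: 19 (5aS,7S,9aS)-7-bromo-2-{[(tert-butyldimethylsilyl)oxy]methyl}-6,6,9a-trimethyl-5a,6,7,8,9,9a-hexahydro-1-benzoxepin-4(5H)-one
Conditions: Cs2CO3 (0.3 equiv), MeCN, rt
Reagents that add atoms: none
Why: Intramolecular oxa-Michael addition (7-endo-dig): the carbonate opens the hemiketal to the tertiary alkoxide, which adds to the β-carbon of the ynone, and protonation of the allenolate gives the vinylogous ester, the hemiketal being only a reversible resting state and the vinylogous ester the thermodynamic sink.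

Step 12
Reactants: 19 (5aS,7S,9aS)-7-bromo-2-{[(tert-butyldimethylsilyl)oxy]methyl}-6,6,9a-trimethyl-5a,6,7,8,9,9a-hexahydro-1-benzoxepin-4(5H)-one
Product: 23 (2R,5aS,7S,9aS)-7-bromo-2-{[(tert-butyldimethylsilyl)oxy]methyl}-6,6,9a-trimethyl-3-methylideneoctahydro-1-benzoxepin-4(2H)-one, via lithium enolate 20 (not isolated), via Mannich base 21 (not isolated), via ammonium iodide 22 (not isolated)
Conditions: L-Selectride (LiBH(s-Bu)3), THF, −78 °C; then CH2=NMe2+ I−, −78 → 0 °C; then MeI, rt; then DBU, rt
Reagents that add atoms: Eschenmoser's salt (N,N-dimethylmethyleneiminium iodide), C=[N+](C)C.[I-]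
Why: Conjugate reduction followed by Mannich methylenation: the bulky hydride should add to the β-carbon of the vinylogous ester from the face opposite the axial C9a methyl group (sets 2R with the silyloxymethyl group equatorial), the regiodefined enolate is aminomethylated at C3 by the iminium salt, and quaternisation then base-induced loss of trimethylamine gives the exocyclic enone.

Step 13
Reactants: 23 (2R,5aS,7S,9aS)-7-bromo-2-{[(tert-butyldimethylsilyl)oxy]methyl}-6,6,9a-trimethyl-3-methylideneoctahydro-1-benzoxepin-4(2H)-one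
Product: 24 (2R,5aS,7S,9aS)-7-bromo-2-(bromomethyl)-6,6,9a-trimethyl-3-methylideneoctahydro-1-benzoxepin-4(2H)-one
Conditions: Ph3PBr2, CH2Cl2, 0 °C → rt
Reagents that add atoms: dibromotriphenylphosphorane, BrP(Br)(c1ccccc1)(c1ccccc1)c1ccccc1
Why: Direct conversion of a silyl ether into a bromide with Ph3PBr2: the primary silyl ether becomes the alkoxyphosphonium bromide, which bromide opens by SN2 at the CH2 group, so the C2 stereocentre is not involved.

Step 14
Reactants: 24 (2R,5aS,7S,9aS)-7-bromo-2-(bromomethyl)-6,6,9a-trimethyl-3-methylideneoctahydro-1-benzoxepin-4(2H)-one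
Product: 25 (2R,4R,5aS,7S,9aS)-7-bromo-2-(bromomethyl)-6,6,9a-trimethyl-3-methylidenedecahydro-1-benzoxepin-4-ol
Conditions: (S)-2-methyl-CBS-oxazaborolidine (20 mol%), catecholborane, toluene, −78 °C
Reagents that add atoms: none
Why: CBS reduction: the oxazaborolidine–borane complex should bind the ketone with the alkenyl side as the large group and deliver hydride 1,2 to the face that gives the 4R allylic alcohol under reagent control, leaving the alkene and both bromides untouched at low temperature.

**Compound list**

1 | 6-methylhept-5-en-2-one | CC(=O)CCC=C(C)C | starting material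
2 | 4-[(2R)-3,3-dimethyloxiran-2-yl]butan-2-one | CC(=O)CC[C@H]1OC1(C)C | intermediate
3 | {4-[(2R)-3,3-dimethyloxiran-2-yl]-2-methylbut-1-en-1-yl}trimethylsilane (E/Z mixture) | C[Si](C)(C)C=C(C)CC[C@H]1OC1(C)C | intermediate
4 | {[(3R)-2-bromo-2,6-dimethyl-7-(trimethylsilyl)hept-6-en-3-yl]oxy}trimethylsilane | C[Si](C)(C)C=C(C)CC[C@@H](O[Si](C)(C)C)C(C)(C)Br | intermediate
5 | (3R)-2-bromo-2,6-dimethyl-7-(trimethylsilyl)hept-6-en-3-ol | C[Si](C)(C)C=C(C)CC[C@@H](O)C(C)(C)Br | intermediate
6 | (3R)-2-bromo-2,6-dimethyl-7-(trimethylsilyl)hept-6-en-3-yl trifluoromethanesulfonate | C[Si](C)(C)C=C(C)CC[C@@H](OS(=O)(=O)C(F)(F)F)C(C)(C)Br | intermediate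
7 | (4S)-4-bromo-1,3,3-trimethylcyclohex-1-ene | CC1=CC(C)(C)[C@@H](Br)CC1 | intermediate
8 | (2S,5S)-5-bromo-2-hydroxy-2,6,6-trimethylcyclohexan-1-one | O=C1C(C)(C)[C@@H](Br)CC[C@]1(C)O | intermediate
9 | (triphenylphosphoranylidene)ketene | O=C=C=P(c1ccccc1)(c1ccccc1)c1ccccc1 | starting material
10 | (1S,4S)-4-bromo-1,3,3-trimethyl-2-oxocyclohexyl (triphenylphosphoranylidene)acetate | O=C1C(C)(C)[C@@H](Br)CC[C@]1(C)OC(=O)C=P(c1ccccc1)(c1ccccc1)c1ccccc1 | intermediate
11 | (5S,7aS)-5-bromo-4,4,7a-trimethyl-5,6,7,7a-tetrahydro-1-benzofuran-2(4H)-one | O=C1C=C2C(C)(C)[C@@H](Br)CC[C@]2(C)O1 | intermediate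
12 | (1S,4S)-4-bromo-2-[(2Z)-2-hydroxyethylidene]-1,3,3-trimethylcyclohexan-1-ol | OC/C=C1/C(C)(C)[C@@H](Br)CC[C@]1(C)O | intermediate
13 | (1S,2S,4S)-4-bromo-2-(2-hydroxyethyl)-1,3,3-trimethylcyclohexan-1-ol | OCC[C@H]1C(C)(C)[C@@H](Br)CC[C@]1(C)O | intermediate
14 | (3aS,5S,7aS)-5-bromo-4,4,7a-trimethyloctahydro-1-benzofuran-2-ol (anomers) | OC1C[C@H]2C(C)(C)[C@@H](Br)CC[C@]2(C)O1 | intermediate
15 | (3aS,5S,7aS)-5-bromo-4,4,7a-trimethylhexahydro-1-benzofuran-2(3H)-one | O=C1C[C@H]2C(C)(C)[C@@H](Br)CC[C@]2(C)O1 | intermediate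
16 | tert-butyldimethyl(prop-2-yn-1-yloxy)silane | C#CCO[Si](C)(C)C(C)(C)C | starting material
17 | {3-[(tert-butyldimethylsilyl)oxy]prop-1-yn-1-yl}lithium | [Li]C#CCO[Si](C)(C)C(C)(C)C | intermediate
18 | 1-[(1S,3S,6S)-3-bromo-6-hydroxy-2,2,6-trimethylcyclohexyl]-5-[(tert-butyldimethylsilyl)oxy]pent-3-yn-2-one | CC(C)(C)[Si](C)(C)OCC#CC(=O)C[C@H]1C(C)(C)[C@@H](Br)CC[C@]1(C)O | intermediate
19 | (5aS,7S,9aS)-7-bromo-2-{[(tert-butyldimethylsilyl)oxy]methyl}-6,6,9a-trimethyl-5a,6,7,8,9,9a-hexahydro-1-benzoxepin-4(5H)-one | CC(C)(C)[Si](C)(C)OCC1=CC(=O)C[C@H]2C(C)(C)[C@@H](Br)CC[C@]2(C)O1 | intermediate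
20 | lithium (2R,5aS,7S,9aS)-7-bromo-2-{[(tert-butyldimethylsilyl)oxy]methyl}-6,6,9a-trimethyl-2,5,5a,6,7,8,9,9a-octahydro-1-benzoxepin-4-olate | C1=C(O[Li])C[C@H]2C(C)(C)[C@@H](Br)CC[C@]2(C)O[C@H]1CO[Si](C)(C)C(C)(C)C | intermediate
21 | (2R,5aS,7S,9aS)-7-bromo-2-{[(tert-butyldimethylsilyl)oxy]methyl}-3-[(dimethylamino)methyl]-6,6,9a-trimethyloctahydro-1-benzoxepin-4(2H)-one (C3 epimers) | CN(C)CC1C(=O)C[C@H]2C(C)(C)[C@@H](Br)CC[C@]2(C)O[C@H]1CO[Si](C)(C)C(C)(C)C | intermediate
22 | {[(2R,5aS,7S,9aS)-7-bromo-2-{[(tert-butyldimethylsilyl)oxy]methyl}-6,6,9a-trimethyl-4-oxodecahydro-1-benzoxepin-3-yl]methyl}trimethylammonium iodide | C[N+](C)(C)CC1C(=O)C[C@H]2C(C)(C)[C@@H](Br)CC[C@]2(C)O[C@H]1CO[Si](C)(C)C(C)(C)C.[I-] | intermediate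
23 | (2R,5aS,7S,9aS)-7-bromo-2-{[(tert-butyldimethylsilyl)oxy]methyl}-6,6,9a-trimethyl-3-methylideneoctahydro-1-benzoxepin-4(2H)-one | C=C1C(=O)C[C@H]2C(C)(C)[C@@H](Br)CC[C@]2(C)O[C@H]1CO[Si](C)(C)C(C)(C)C | intermediate
24 | (2R,5aS,7S,9aS)-7-bromo-2-(bromomethyl)-6,6,9a-trimethyl-3-methylideneoctahydro-1-benzoxepin-4(2H)-one | C=C1C(=O)C[C@H]2C(C)(C)[C@@H](Br)CC[C@]2(C)O[C@H]1CBr | intermediate
25 | (2R,4R,5aS,7S,9aS)-7-bromo-2-(bromomethyl)-6,6,9a-trimethyl-3-methylidenedecahydro-1-benzoxepin-4-ol | C=C1[C@H](O)C[C@H]2C(C)(C)[C@@H](Br)CC[C@]2(C)O[C@H]1CBr | target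

**Step count and risks**

Total step count: 14. Longest linear sequence: 14 steps (1 to 25; 9 and 16 are bought).

The three steps most likely to fail are 11, 4 and 8.

In step 11 the alkoxide may stay parked as the five-membered hemiketal, or base may isomerise the propargylic ether to an allenyl ketone faster than the seven-membered ring closes. The fallback sets out from 18: diethylamine is added across the ynone (aza-Michael) to give the enaminone 1-[(1S,3S,6S)-3-bromo-6-hydroxy-2,2,6-trimethylcyclohexyl]-5-[(tert-butyldimethylsilyl)oxy]-4-(diethylamino)pent-3-en-2-one F1. Warming F1 with CF3CO2H (cat.) in toluene then lets the tertiary hydroxyl close the ring by addition–elimination on the protonated vinylogous amide, with loss of diethylamine. It comes back to the route at 19.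

In step 4 enantiopurity may be lost by bromonium transfer between alkenes, and the triflate may eliminate or never form cleanly on the hindered carbinol. The fallback sets out from 3: Li2NiBr4 in THF opens the epoxide by SN2 at the secondary carbon with inversion to give (3S)-3-bromo-2,6-dimethyl-7-(trimethylsilyl)hept-6-en-2-ol F2. Ionising its tertiary hydroxyl with SnCl4 in CH2Cl2 at −78 °C generates the same bromonium ion with the carbon–bromine bond already in place, so the configuration is retained, and the vinylsilane closes the ring as before. It comes back at 7.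

In step 8 facial selectivity may be poor, with hydrogen delivered on the side of the angular methyl group to give the cis-fused series, or the iridium catalyst may isomerise or ionise the allylic diol. The fallback sets out from 11: conjugate reduction of the butenolide with Stryker's reagent [(Ph3P)CuH]6 in wet toluene delivers a nucleophilic hydride to C3a along the axial trajectory opposite both flanking axial methyl groups, and protonation at C3 follows. It comes back at 15 directly, bypassing 12 and 13, and no new compound arises (F0).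

Further compounds
F1 | step 11 | 1-[(1S,3S,6S)-3-bromo-6-hydroxy-2,2,6-trimethylcyclohexyl]-5-[(tert-butyldimethylsilyl)oxy]-4-(diethylamino)pent-3-en-2-one | CCN(CC)C(CO[Si](C)(C)C(C)(C)C)=CC(=O)C[C@H]1C(C)(C)[C@@H](Br)CC[C@]1(C)O
F2 | step 4 | (3S)-3-bromo-2,6-dimethyl-7-(trimethylsilyl)hept-6-en-2-ol | C[Si](C)(C)C=C(C)CC[C@H](Br)C(C)(C)O
F0 | step 8 | none | none
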